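**Plan**

- Retrosynthesis (prostaglandin numbering): remove the 15-acetyl group; cut C7–C8 (α-chain as a (Z)-allylic bromide); cut the two ring bonds C11–C12 and C8–C9, which opens the cyclopentenone to methyl 3-nitropropanoate (C9–C10–C11) and a 2,4-dienal (C12, C8 and the ω-chain, its formyl carbon serving as a disposable activator); cut the dienal by Wittig reaction and cross-metathesis back to (S)-oct-1-en-3-ol.
- Forward: ω-chain dienal (steps 1–2); the ring is built in one flask by Michael addition and Claisen ring closure (step 3); the α-chain bromide (steps 4–6) is joined at C8 (step 7); formyl and nitro groups are expelled to unveil the enone (step 8); acetylation (step 9).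
- Enabling feature: in the cyclopent-2-enone ring, C9(=O)–C10=C11 is an acrylate unit whose β-carbon C11 must bond as a nucleophile and whose carbonyl carbon C9 as an acyl donor, while C12 and C8 are the β- and α-carbons of an enal. The nitro group of methyl 3-nitropropanoate supplies the C11 carbanion and later leaves as nitrite to create C10=C11.
- Stereochemistry: C15 is bought with the starting alcohol; C12 is set by the (S)-diphenylprolinol silyl ether catalyst in step 3; C8 settles trans to the C12 chain by equilibration next to the ketone in step 8; 13E comes from cross-metathesis and 5Z from a non-stabilized Wittig reaction.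

Key step: step 3

Remark: the 2-formyl ketone made in the key step should exist largely as its hydroxymethylene enol and is drawn as the keto aldehyde; the nitro-bearing and formyl-bearing ring carbons of the ring intermediates are left undefined because both are planarized or reset later.

**Route**

Step 1
Reactants: 1 (3S)-oct-1-en-3-ol; 2 (2E)-but-2-enal (excess)
Product: 3 (2E,4S)-4-hydroxynon-2-enal
Conditions: RuCl2(=CH-C6H4-2-OiPr)(H2IMes) (second-generation Hoveyda–Grubbs catalyst, H2IMes = 1,3-dimesitylimidazolidin-2-ylidene, 3 mol %), CH2Cl2, 40 °C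
Reagents that add atoms: none
Why: Olefin cross-metathesis of the secondary allylic alcohol with an excess of the electron-poor enal should give the (E)-hydroxy enal with loss of propene and without touching the carbinol stereocenter.

Step 2
Reactants: 3 (2E,4S)-4-hydroxynon-2-enal; 4 (triphenylphosphoranylidene)acetaldehyde
Product: 5 (2E,4E,6S)-6-hydroxyundeca-2,4-dienal
Conditions: toluene, 70 °C
Reagents that add atoms: none
Why: Wittig olefination with the stabilized formylmethylene ylide should add to the aldehyde only and give the new double bond with (E)-geometry, the vinylogous product being less electrophilic than 3.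

Step 3
Reactants: 5 (2E,4E,6S)-6-hydroxyundeca-2,4-dienal; 6 methyl 3-nitropropanoate (1.5 equiv)
Product: 8 (2R)-2-[(1E,3S)-3-hydroxyoct-1-en-1-yl]-3-nitro-5-oxocyclopentane-1-carbaldehyde, via Michael adduct 7 (not isolated)
Conditions: (S)-2-[diphenyl(trimethylsilyloxy)methyl]pyrrolidine (10 mol %), PhCO2H (20 mol %), MeOH, rt; then NaOMe (3.5 equiv), MeOH (dilute), 0 °C to rt; AcOH quench
Reagents that add atoms: none
Why: Proposed new method: the (E)-iminium ion formed from 5 and the secondary amine takes up the nitronate of 6 at C3 of the dienal (Michael addition, future C11–C12 bond), and after methoxide is added the aldehyde enolate of 7 attacks the methyl ester and expels methoxide (Claisen condensation of the Dieckmann type, future C8–C9 bond), so that the nitro ester acts as an acrylate with a nucleophilic β-carbon and an electrophilic carbonyl carbon; the closest known reaction types are the diarylprolinol silyl ether-catalysed Michael addition of nitroalkanes to enals followed by a ring-closing Henry or aldol step, and the Dieckmann condensation, whereas ring-closing acylation by an aldehyde enolate after an iminium-catalysed Michael addition has not been shown. The ring closes in the 5-(enolexo)-exo-trig mode at the ester carbonyl. The one lasting new stereocenter (C2 of 8, C12 of the target) is controlled by the catalyst, whose diphenyl(trimethylsilyloxy)methyl group shields one face of the s-trans iminium ion, so that the (S)-catalyst should give the configuration needed for 12S; the nitro-bearing and formyl-bearing carbons are not controlled and are planarized or reset later, and C15 is not touched. The step needs 1,4- instead of 1,6-addition to the dienal, which iminium activation of 2,4-dienals is expected to provide, and it needs acylation by the aldehyde α-carbon alone, which the substrate secures because methoxide turns the nitro group into its nitronate, and the nitronate cannot leave in a retro-Michael step, cannot lose nitrite and disfavours deprotonation of the neighbouring ester α-carbon. Deprotonation of the 2-formyl ketone as it forms should pull the condensation to completion.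

Step 4
Reactants: 9 (4-carboxybutyl)triphenylphosphonium bromide; 10 [(tert-butyldimethylsilyl)oxy]acetaldehyde
Product: 12 (5Z)-7-[(tert-butyldimethylsilyl)oxy]hept-5-enoic acid, via phosphorus ylide 11 (not isolated)
Conditions: NaN(SiMe3)2 (2.1 equiv), THF, 0 °C; then 10, −78 °C to rt; cold dilute HCl work-up (pH 4)
Reagents that add atoms: none
Why: Wittig reaction of the non-stabilized ylide with the α-silyloxy aldehyde under kinetic control should give the (Z)-alkene.

Step 5
Reactants: 12 (5Z)-7-[(tert-butyldimethylsilyl)oxy]hept-5-enoic acid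
Product: 13 methyl (5Z)-7-hydroxyhept-5-enoate
Conditions: MeOH, HCl (cat.), 0 °C to rt
Reagents that add atoms: methanol, CO
Why: Fischer esterification in methanolic HCl, which at the same time removes the silyl ether by acid-catalysed methanolysis.

Step 6
Reactants: 13 methyl (5Z)-7-hydroxyhept-5-enoate
Product: 14 methyl (5Z)-7-bromohept-5-enoate
Conditions: CBr4, PPh3, CH2Cl2, 0 °C
Reagents that add atoms: tetrabromomethane, BrC(Br)(Br)Br
Why: Appel reaction, in which bromide displaces the oxyphosphonium group at the primary allylic carbon by SN2 and the (Z)-double bond should stay untouched at low temperature.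

Step 7
Reactants: 8 (2R)-2-[(1E,3S)-3-hydroxyoct-1-en-1-yl]-3-nitro-5-oxocyclopentane-1-carbaldehyde; 14 methyl (5Z)-7-bromohept-5-enoate
Product: 15 methyl (5Z)-7-[(2R)-1-formyl-2-[(1E,3S)-3-hydroxyoct-1-en-1-yl]-3-nitro-5-oxocyclopentyl]hept-5-enoate
Conditions: K2CO3 (1.0 equiv), NaI (10 mol %), acetone, 0 °C to rt
Reagents that add atoms: none
Why: Enolate C-alkylation (SN2) of the hydroxymethylene ketone with the soft primary allylic halide, the classical formyl-activated α-alkylation of a ketone, in which one equivalent of carbonate should deprotonate the more acidic and faster-ionizing formyl ketone in preference to the secondary nitro group, and the configuration of the new quaternary carbon is of no consequence because the formyl group is removed in the next step.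

Step 8
Reactants: 15 methyl (5Z)-7-[(2R)-1-formyl-2-[(1E,3S)-3-hydroxyoct-1-en-1-yl]-3-nitro-5-oxocyclopentyl]hept-5-enoate
Product: 17 methyl (5Z)-7-[(1R,2S)-2-[(1E,3S)-3-hydroxyoct-1-en-1-yl]-5-oxocyclopent-3-en-1-yl]hept-5-enoate, via nitro ketone 16 (not isolated)
Conditions: K2CO3 (1.2 equiv), MeOH, −10 to 0 °C; pH 7 phosphate buffer quench
Reagents that add atoms: none
Why: Methoxide adds to the non-enolizable formyl group and retro-Claisen cleavage releases methyl formate, the β-nitro ketone 16 then loses nitrous acid by E1cB elimination to the enone, and C8 is protonated and equilibrated next to the ketone to the more stable trans arrangement with the C12 chain (8R).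

Step 9
Reactants: 17 methyl (5Z)-7-[(1R,2S)-2-[(1E,3S)-3-hydroxyoct-1-en-1-yl]-5-oxocyclopent-3-en-1-yl]hept-5-enoate
Product: 18 methyl (5Z)-7-[(1R,2S)-2-[(1E,3S)-3-(acetyloxy)oct-1-en-1-yl]-5-oxocyclopent-3-en-1-yl]hept-5-enoate
Conditions: Ac2O, pyridine, 4-(dimethylamino)pyridine (5 mol %), CH2Cl2, 0 °C
Reagents that add atoms: acetic anhydride, CC(=O)OC(C)=O
Why: Acetylation of the secondary allylic alcohol under nucleophilic catalysis, which should leave the stereocenters and the enone unchanged.

**Compound list**

1 | (3S)-oct-1-en-3-ol | CCCCC[C@@H](C=C)O | starting material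
2 | (2E)-but-2-enal | C/C=C/C=O | starting material
3 | (2E,4S)-4-hydroxynon-2-enal | CCCCC[C@@H](/C=C/C=O)O | intermediate
4 | (triphenylphosphoranylidene)acetaldehyde | O=CC=P(c1ccccc1)(c1ccccc1)c1ccccc1 | starting material
5 | (2E,4E,6S)-6-hydroxyundeca-2,4-dienal | CCCCC[C@@H](/C=C/C=C/C=O)O | intermediate
6 | methyl 3-nitropropanoate | COC(=O)CC[N+](=O)[O-] | starting material
7 | methyl (4S,5E,7S)-7-hydroxy-3-nitro-4-(2-oxoethyl)dodec-5-enoate (both C3 epimers) | CCCCC[C@@H](/C=C/[C@H](CC=O)C(CC(=O)OC)[N+](=O)[O-])O | intermediate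
8 | (2R)-2-[(1E,3S)-3-hydroxyoct-1-en-1-yl]-3-nitro-5-oxocyclopentane-1-carbaldehyde (C1 and C3 undefined) | CCCCC[C@@H](/C=C/[C@H]1C([N+](=O)[O-])CC(=O)C1C=O)O | intermediate
9 | (4-carboxybutyl)triphenylphosphonium bromide | OC(=O)CCCC[P+](c1ccccc1)(c1ccccc1)c1ccccc1.[Br-] | starting material
10 | [(tert-butyldimethylsilyl)oxy]acetaldehyde | O=CCO[Si](C)(C)C(C)(C)C | starting material
11 | sodium 5-(triphenylphosphoranylidene)pentanoate | [Na+].[O-]C(=O)CCCC=P(c1ccccc1)(c1ccccc1)c1ccccc1 | intermediate
12 | (5Z)-7-[(tert-butyldimethylsilyl)oxy]hept-5-enoic acid | OC(=O)CCC/C=C\CO[Si](C)(C)C(C)(C)C | intermediate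
13 | methyl (5Z)-7-hydroxyhept-5-enoate | COC(=O)CCC/C=C\CO | intermediate
14 | methyl (5Z)-7-bromohept-5-enoate | COC(=O)CCC/C=C\CBr | intermediate
15 | methyl (5Z)-7-[(2R)-1-formyl-2-[(1E,3S)-3-hydroxyoct-1-en-1-yl]-3-nitro-5-oxocyclopentyl]hept-5-enoate (C1 and C3 of the ring undefined) | CCCCC[C@@H](/C=C/[C@H]1C([N+](=O)[O-])CC(=O)C1(C=O)C/C=C\CCCC(=O)OC)O | intermediate
16 | methyl (5Z)-7-[(2R)-2-[(1E,3S)-3-hydroxyoct-1-en-1-yl]-3-nitro-5-oxocyclopentyl]hept-5-enoate (C1 and C3 of the ring undefined) | CCCCC[C@@H](/C=C/[C@H]1C([N+](=O)[O-])CC(=O)C1C/C=C\CCCC(=O)OC)O | intermediate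
17 | methyl (5Z)-7-[(1R,2S)-2-[(1E,3S)-3-hydroxyoct-1-en-1-yl]-5-oxocyclopent-3-en-1-yl]hept-5-enoate | CCCCC[C@@H](/C=C/[C@H]1C=CC(=O)[C@@H]1C/C=C\CCCC(=O)OC)O | intermediate
18 | methyl (5Z)-7-[(1R,2S)-2-[(1E,3S)-3-(acetyloxy)oct-1-en-1-yl]-5-oxocyclopent-3-en-1-yl]hept-5-enoate | CCCCC[C@@H](/C=C/[C@H]1C=CC(=O)[C@@H]1C/C=C\CCCC(=O)OC)OC(C)=O | target

**Step count and risks**

Total step count: 9. Longest linear sequence: 6 steps (steps 1, 2, 3, 7, 8, 9 from 1; the α-chain branch, steps 4, 5, 6, 7, 8, 9 from 9, is equally long).

Steps most likely to fail: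

1. Step 3 (bears the label). What may go wrong: the aldehyde of 7 may undergo intermolecular aldol condensation faster than the ring-closing acylation, or the ester may not be electrophilic enough for the aldehyde enolate. The fallback uses known chemistry only, sets out from 5 (with 6) and comes back to the route at 17. The Michael addition alone (the first stage of step 3) is run and 7 is isolated. Oxidation of its aldehyde with NaClO2, NaH2PO4 and 2-methylbut-2-ene in tBuOH/H2O should give (3S,4E,6S)-6-hydroxy-3-(3-methoxy-1-nitro-3-oxopropyl)undec-4-enoic acid F1. Esterification of the acid alone with O-tert-butyl-N,N′-diisopropylisourea should give 1-tert-butyl 6-methyl (3S)-3-[(1E,3S)-3-hydroxyoct-1-en-1-yl]-4-nitrohexanedioate F2. Dieckmann condensation (KOtBu, 3.5 equiv, THF, −30 °C), in which the tert-butyl ester enolate attacks the methyl ester while the nitronate blocks the other α-position, should give tert-butyl (2R)-2-[(1E,3S)-3-hydroxyoct-1-en-1-yl]-3-nitro-5-oxocyclopentane-1-carboxylate F3. C-alkylation of this β-keto ester with 14 (K2CO3, acetone) should give tert-butyl (2R)-2-[(1E,3S)-3-hydroxyoct-1-en-1-yl]-1-[(2Z)-7-methoxy-7-oxohept-2-en-1-yl]-3-nitro-5-oxocyclopentane-1-carboxylate F4. Brief treatment with CF3CO2H (CH2Cl2, 0 °C to rt) removes the tert-butyl group; the β-keto acid so formed, which is the acid reached from 15 in the fallback for step 8 and is listed there, loses carbon dioxide to give 16, and Et3N then eliminates nitrous acid to give 17.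

2. Step 7. What may go wrong: alkylation of the ambident enolate at the formyl oxygen instead of at carbon, and consumption of the bromide by the nitronate if the nitro group is deprotonated as well. The fallback sets out from 8 and comes back to the route at 17. Tsuji–Trost allylation of 8 with allyl methyl carbonate and Pd(PPh3)4 (2 mol %, THF, rt) proceeds under neutral conditions at carbon of the soft enolate and should give (2R)-2-[(1E,3S)-3-hydroxyoct-1-en-1-yl]-3-nitro-5-oxo-1-(prop-2-en-1-yl)cyclopentane-1-carbaldehyde F5. K2CO3 in MeOH, as in step 8, should remove the formyl group to give (3R)-3-[(1E,3S)-3-hydroxyoct-1-en-1-yl]-4-nitro-2-(prop-2-en-1-yl)cyclopentan-1-one F6, which is not isolated and loses nitrous acid in the same flask to give (4S,5R)-4-[(1E,3S)-3-hydroxyoct-1-en-1-yl]-5-(prop-2-en-1-yl)cyclopent-2-en-1-one F7. Z-selective cross-metathesis of the terminal alkene of this enone with methyl hex-5-enoate, using the cyclometalated ruthenium nitrato catalyst Ru(κ2-O2NO)(=CH-C6H4-2-OiPr)(C,C-chelating 1-(adamantan-1-yl)-3-(2,6-diisopropylphenyl)imidazolidin-2-ylidene), which should leave the internal (E)-alkene alone, should give 17.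

3. Step 8. What may go wrong: once the enone is exposed to carbonate and methoxide, deprotonation at C12 can cause epimerization there and migration of the ring double bond into conjugation with the side-chain alkene. The fallback sets out from 15 and comes back to the route at 17. The formyl group is oxidized with NaClO2, NaH2PO4 and 2-methylbut-2-ene to (2R)-2-[(1E,3S)-3-hydroxyoct-1-en-1-yl]-1-[(2Z)-7-methoxy-7-oxohept-2-en-1-yl]-3-nitro-5-oxocyclopentane-1-carboxylic acid F8. This β-keto acid loses carbon dioxide under the weakly acidic conditions to give 16, which is isolated. Et3N (CH2Cl2, −20 °C) then eliminates nitrous acid to give 17, so the enone meets only a tertiary amine.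

Further compounds
F1 | step 3 | (3S,4E,6S)-6-hydroxy-3-(3-methoxy-1-nitro-3-oxopropyl)undec-4-enoic acid | CCCCC[C@@H](/C=C/[C@H](CC(=O)O)C(CC(=O)OC)[N+](=O)[O-])O
F2 | step 3 | 1-tert-butyl 6-methyl (3S)-3-[(1E,3S)-3-hydroxyoct-1-en-1-yl]-4-nitrohexanedioate | CCCCC[C@@H](/C=C/[C@H](CC(=O)OC(C)(C)C)C(CC(=O)OC)[N+](=O)[O-])O
F3 | step 3 | tert-butyl (2R)-2-[(1E,3S)-3-hydroxyoct-1-en-1-yl]-3-nitro-5-oxocyclopentane-1-carboxylate | CCCCC[C@@H](/C=C/[C@H]1C([N+](=O)[O-])CC(=O)C1C(=O)OC(C)(C)C)O
F4 | step 3 | tert-butyl (2R)-2-[(1E,3S)-3-hydroxyoct-1-en-1-yl]-1-[(2Z)-7-methoxy-7-oxohept-2-en-1-yl]-3-nitro-5-oxocyclopentane-1-carboxylate | CCCCC[C@@H](/C=C/[C@H]1C([N+](=O)[O-])CC(=O)C1(C(=O)OC(C)(C)C)C/C=C\CCCC(=O)OC)O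
F5 | step 7 | (2R)-2-[(1E,3S)-3-hydroxyoct-1-en-1-yl]-3-nitro-5-oxo-1-(prop-2-en-1-yl)cyclopentane-1-carbaldehyde | CCCCC[C@@H](/C=C/[C@H]1C([N+](=O)[O-])CC(=O)C1(C=O)CC=C)O
F6 | step 7 | (3R)-3-[(1E,3S)-3-hydroxyoct-1-en-1-yl]-4-nitro-2-(prop-2-en-1-yl)cyclopentan-1-one | CCCCC[C@@H](/C=C/[C@H]1C([N+](=O)[O-])CC(=O)C1CC=C)O
F7 | step 7 | (4S,5R)-4-[(1E,3S)-3-hydroxyoct-1-en-1-yl]-5-(prop-2-en-1-yl)cyclopent-2-en-1-one | CCCCC[C@@H](/C=C/[C@H]1C=CC(=O)[C@@H]1CC=C)O
F8 | step 8 | (2R)-2-[(1E,3S)-3-hydroxyoct-1-en-1-yl]-1-[(2Z)-7-methoxy-7-oxohept-2-en-1-yl]-3-nitro-5-oxocyclopentane-1-carboxylic acid | CCCCC[C@@H](/C=C/[C@H]1C([N+](=O)[O-])CC(=O)C1(C(=O)O)C/C=C\CCCC(=O)OC)O
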